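**Retrosynthetic overview**

1. Pervilleanone 20 comes from its 7,2'-bis(triisopropylsilyl) ether 19 by Si–O cleavage.
2. The route rests on one feature of ring C: C2 is a CH2 group bonded only to O1 and C3. Cutting C2–C3 turns C2 into the methyl group of a ring A methyl ether and C3 into a carbene carbon held between the C4 carbonyl and ring B, which is diazo ketone 17.
3. 17 comes from deoxybenzoin 16 by diazo transfer; 16 comes from the ring A aryl Grignard reagent 14 and the ring B arylacetaldehyde 11 (C4–C4a bond), followed by oxidation.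
4. 11 comes from salicylaldehyde 8 by O-silylation and one-carbon homologation; 8 comes from 2-methoxyresorcinol 1 by formylation, 4-O-prenylation, aromatic Claisen rearrangement (places the 2-methylbut-3-en-2-yl group at C5') and 4-O-methylation.
5. Rings A and B are bought as benzene rings; ring C is the only ring made, and it is closed in the step that also sets C3.

Key step: step 12

Abbreviations: TIPS = triisopropylsilyl; TIPSOTf = triisopropylsilyl triflate; p-ABSA = 4-acetamidobenzenesulfonyl azide; DMP = Dess–Martin periodinane; Rh2(S-PTTL)4 = dirhodium tetrakis[N-phthaloyl-(S)-tert-leucinate].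

Assumption: Rh2(S-PTTL)4 is taken to give the (R) configuration at C3; the sense of induction cannot be predicted with certainty and must be checked on the first batch, and Rh2(R-PTTL)4 is used if the (S) enantiomer predominates.

**Route**

Step 1
Reactants: 1 2-methoxyresorcinol
Product: 3 2,4-dihydroxy-3-methoxybenzaldehyde, via iminium chloride 2 (not isolated)
Conditions: POCl3, DMF, MeCN, −15 °C → rt; then H2O, 50 °C
Reagents that add atoms: N,N-dimethylformamide CN(C)C=O (formyl carbon); water O (carbonyl oxygen)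
Why: Vilsmeier–Haack formylation; the position para to one hydroxyl and ortho to the other is by far the most nucleophilic, and the two such positions of the symmetrical diol are equivalent, so a single aldehyde should result after hydrolysis of iminium salt 2.

Step 2
Reactants: 3 2,4-dihydroxy-3-methoxybenzaldehyde; 4 prenyl bromide
Product: 5 2-hydroxy-3-methoxy-4-(3-methylbut-2-enyloxy)benzaldehyde
Conditions: K2CO3 (1.1 equiv.), acetone, rt
Reagents that add atoms: none
Why: Williamson ether synthesis; the 4-hydroxyl para to the formyl group is the more acidic and is free, whereas the 2-hydroxyl is held in a hydrogen bond to the aldehyde, so alkylation should occur at O-4 only.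

Step 3
Reactants: 5 2-hydroxy-3-methoxy-4-(3-methylbut-2-enyloxy)benzaldehyde
Product: 7 2,4-dihydroxy-3-methoxy-5-(2-methylbut-3-en-2-yl)benzaldehyde, via dienone 6 (not isolated)
Conditions: EtOH–H2O (4:1), 130 °C, sealed tube, argon
Reagents that add atoms: none
Why: Aromatic Claisen rearrangement: the [3,3] shift joins the dimethyl-substituted allyl terminus to C5, the only ortho carbon that carries hydrogen (C3 is blocked by OCH3), dienone 6 re-aromatises by tautomerisation, the allyl inversion delivers the 2-methylbut-3-en-2-yl group, and the protic medium accelerates the shift so that the temperature stays below that of the abnormal Claisen and cyclisation pathways.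

Step 4
Reactants: 7 2,4-dihydroxy-3-methoxy-5-(2-methylbut-3-en-2-yl)benzaldehyde
Product: 8 2-hydroxy-3,4-dimethoxy-5-(2-methylbut-3-en-2-yl)benzaldehyde
Conditions: MeI (1.1 equiv.), K2CO3 (1.1 equiv.), acetone, rt
Reagents that add atoms: iodomethane CI
Why: Williamson methylation; the 4-phenoxide (para to the aldehyde) forms first and the small electrophile tolerates the two ortho substituents, while the hydrogen-bonded 2-hydroxyl needs forcing conditions to react.

Step 5
Reactants: 8 2-hydroxy-3,4-dimethoxy-5-(2-methylbut-3-en-2-yl)benzaldehyde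
Product: 9 3,4-dimethoxy-5-(2-methylbut-3-en-2-yl)-2-(triisopropylsilyloxy)benzaldehyde
Conditions: TIPSOTf, 2,6-lutidine, CH2Cl2, 0 °C → rt
Reagents that add atoms: triisopropylsilyl trifluoromethanesulfonate CC(C)[Si](C(C)C)(C(C)C)OS(=O)(=O)C(F)(F)F
Why: O-silylation of a phenol; the silyl triflate is reactive enough for the hindered, hydrogen-bonded hydroxyl, and the bulky silyl ether later shields O-2' and carries no oxygen-activated C–H bond within reach of the carbene.

Step 6
Reactants: 9 3,4-dimethoxy-5-(2-methylbut-3-en-2-yl)-2-(triisopropylsilyloxy)benzaldehyde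
Product: 10 [2,3-dimethoxy-6-(2-methoxyethenyl)-4-(2-methylbut-3-en-2-yl)phenoxy]triisopropylsilane (E/Z mixture)
Conditions: MeOCH2PPh3Cl, KOtBu, THF, 0 °C; then 9, 0 °C → rt
Reagents that add atoms: (methoxymethyl)triphenylphosphonium chloride COC[P+](c1ccccc1)(c1ccccc1)c1ccccc1.[Cl-]
Why: Wittig methoxymethylenation; the small, reactive ylide adds to hindered aryl aldehydes, and both alkene isomers lead to the same aldehyde in the next step.

Step 7
Reactants: 10 [2,3-dimethoxy-6-(2-methoxyethenyl)-4-(2-methylbut-3-en-2-yl)phenoxy]triisopropylsilane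
Product: 11 2-[3,4-dimethoxy-5-(2-methylbut-3-en-2-yl)-2-(triisopropylsilyloxy)phenyl]acetaldehyde
Conditions: 2 M aq. HCl, THF, rt; used crude
Reagents that add atoms: water O
Why: Acid-catalysed enol ether hydrolysis through the oxocarbenium ion and hemiacetal; the aryl TIPS ether and the monosubstituted alkene next to a quaternary carbon should be inert to dilute acid at room temperature.

Step 8
Reactants: 12 4-bromo-3-methoxyphenol
Product: 13 (4-bromo-3-methoxyphenoxy)triisopropylsilane
Conditions: TIPSCl, imidazole, DMF, rt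
Reagents that add atoms: triisopropylsilyl chloride CC(C)[Si](Cl)(C(C)C)C(C)C
Why: Standard O-silylation of an unhindered phenol, which masks the acidic proton before the organomagnesium step.

Step 9
Reactants: 13 (4-bromo-3-methoxyphenoxy)triisopropylsilane; 11 2-[3,4-dimethoxy-5-(2-methylbut-3-en-2-yl)-2-(triisopropylsilyloxy)phenyl]acetaldehyde
Product: 15 rac-1-[2-methoxy-4-(triisopropylsilyloxy)phenyl]-2-[3,4-dimethoxy-5-(2-methylbut-3-en-2-yl)-2-(triisopropylsilyloxy)phenyl]ethanol, via Grignard reagent 14 (not isolated)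
Conditions: 13, Mg turnings (I2-activated), THF, reflux; then 11, THF, −78 → 0 °C; sat. aq. NH4Cl
Reagents that add atoms: none
Why: Grignard addition of an aryl magnesium bromide to an aldehyde, which forms the C4–C4a bond; low temperature favours 1,2-addition over enolisation, and the carbinol centre is racemic and is removed in the next step.

Step 10
Reactants: 15 rac-1-[2-methoxy-4-(triisopropylsilyloxy)phenyl]-2-[3,4-dimethoxy-5-(2-methylbut-3-en-2-yl)-2-(triisopropylsilyloxy)phenyl]ethanol
Product: 16 1-[2-methoxy-4-(triisopropylsilyloxy)phenyl]-2-[3,4-dimethoxy-5-(2-methylbut-3-en-2-yl)-2-(triisopropylsilyloxy)phenyl]ethanone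
Conditions: DMP, pyridine, CH2Cl2, 0 °C → rt
Reagents that add atoms: none
Why: Dess–Martin oxidation of a secondary benzylic alcohol under near-neutral conditions that leave silyl ethers, the vinyl group and the electron-rich arenes untouched.

Step 11
Reactants: 16 1-[2-methoxy-4-(triisopropylsilyloxy)phenyl]-2-[3,4-dimethoxy-5-(2-methylbut-3-en-2-yl)-2-(triisopropylsilyloxy)phenyl]ethanone
Product: 17 2-diazo-1-[2-methoxy-4-(triisopropylsilyloxy)phenyl]-2-[3,4-dimethoxy-5-(2-methylbut-3-en-2-yl)-2-(triisopropylsilyloxy)phenyl]ethanone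
Conditions: p-ABSA, DBU, MeCN, 0 °C → rt
Reagents that add atoms: 4-acetamidobenzenesulfonyl azide CC(=O)Nc1ccc(cc1)S(=O)(=O)N=[N+]=[N-]
Why: Regitz diazo transfer; the CH2 group between the ketone and ring B is acidic enough for DBU, and its enolate takes up the terminal N2 unit of the sulfonyl azide without prior activation.

Step 12
Reactants: 17 2-diazo-1-[2-methoxy-4-(triisopropylsilyloxy)phenyl]-2-[3,4-dimethoxy-5-(2-methylbut-3-en-2-yl)-2-(triisopropylsilyloxy)phenyl]ethanone
Product: 19 (R)-7,2'-bis-O-(triisopropylsilyl)pervilleanone, via rhodium carbene 18 (not isolated)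
Conditions: Rh2(S-PTTL)4 (2 mol %), toluene (0.01 M), 4 Å MS, slow addition of 17, 0 °C → rt
Reagents that add atoms: none
Why: Rh2(S-PTTL)4, a divalent rhodium carboxylate dimer, expels N2 from 17 to give the electrophilic aryl keto carbene 18 at C3, which takes a hydride-like hydrogen from the ring A OCH3 group while the C2–C3 bond forms in the same three-centre transition state (concerted intramolecular carbene C–H insertion). The closest known reaction types are the dirhodium-catalysed insertion of 2-alkoxyphenyl α-diazo ketones into the C–H bond next to the ether oxygen to give chroman-4-ones, and the insertion of aryl-substituted rhodium carbenes into C–H bonds of aryl methyl ethers. Ring C closes as a six-membered ring by a formal 1,6-insertion, the carbene carbon C3 and the methyl carbon (the future C2) being linked through C4, C4a, C8a and O1. C3 is the only new stereocentre; its configuration is fixed by the N-phthaloyl-tert-leucinate ligands, which leave one face of the carbene open to the C–H bond, and it forms under neutral conditions so that it is not enolised. Insertion must win over the five-membered oxonium ylide at O1 (reversible, since methyl migrates poorly and a non-polar solvent disfavours the zwitterion), over intermolecular attack on the vinyl group (high dilution, slow addition) and over other C–H sites: the 3'- and 4'-OCH3 groups are meta and para to C1' and cannot reach C3, O-2' is too close, and the isopropyl C–H bonds on silicon are shielded and not activated by oxygen.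

Step 13
Reactants: 19 (R)-7,2'-bis-O-(triisopropylsilyl)pervilleanone
Product: 20 pervilleanone
Conditions: HF·pyridine, pyridine, THF, 0 °C → rt
Reagents that add atoms: none
Why: Fluoride-driven cleavage of both aryl silyl ethers in an acidic, pyridine-buffered medium in which no phenoxide or enolate forms, so the acidic C3–H between the ketone and ring B should not exchange and the (R) centre is kept; the vinyl group and the methyl ethers are inert.

**Compound list**

1 | 2-methoxyresorcinol (2-methoxybenzene-1,3-diol) | COc1c(O)cccc1O | starting material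
2 | N-[(2,4-dihydroxy-3-methoxyphenyl)methylidene]-N-methylmethanaminium chloride (iminium chloride) | C[N+](C)=Cc1ccc(O)c(OC)c1O.[Cl-] | intermediate (not isolated)
3 | 2,4-dihydroxy-3-methoxybenzaldehyde | O=Cc1ccc(O)c(OC)c1O | intermediate
4 | prenyl bromide (1-bromo-3-methylbut-2-ene) | CC(C)=CCBr | starting material
5 | 2-hydroxy-3-methoxy-4-(3-methylbut-2-enyloxy)benzaldehyde | O=Cc1ccc(OCC=C(C)C)c(OC)c1O | intermediate
6 | 4-formyl-3-hydroxy-2-methoxy-6-(2-methylbut-3-en-2-yl)cyclohexa-2,4-dien-1-one (racemic dienone) | O=CC1=CC(C(C)(C)C=C)C(=O)C(OC)=C1O | intermediate (not isolated)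
7 | 2,4-dihydroxy-3-methoxy-5-(2-methylbut-3-en-2-yl)benzaldehyde | O=Cc1cc(C(C)(C)C=C)c(O)c(OC)c1O | intermediate
8 | 2-hydroxy-3,4-dimethoxy-5-(2-methylbut-3-en-2-yl)benzaldehyde | O=Cc1cc(C(C)(C)C=C)c(OC)c(OC)c1O | intermediate
9 | 3,4-dimethoxy-5-(2-methylbut-3-en-2-yl)-2-(triisopropylsilyloxy)benzaldehyde | O=Cc1cc(C(C)(C)C=C)c(OC)c(OC)c1O[Si](C(C)C)(C(C)C)C(C)C | intermediate
10 | [2,3-dimethoxy-6-(2-methoxyethenyl)-4-(2-methylbut-3-en-2-yl)phenoxy]triisopropylsilane (E/Z mixture) | COC=Cc1cc(C(C)(C)C=C)c(OC)c(OC)c1O[Si](C(C)C)(C(C)C)C(C)C | intermediate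
11 | 2-[3,4-dimethoxy-5-(2-methylbut-3-en-2-yl)-2-(triisopropylsilyloxy)phenyl]acetaldehyde | O=CCc1cc(C(C)(C)C=C)c(OC)c(OC)c1O[Si](C(C)C)(C(C)C)C(C)C | intermediate
12 | 4-bromo-3-methoxyphenol | COc1cc(O)ccc1Br | starting material
13 | (4-bromo-3-methoxyphenoxy)triisopropylsilane | COc1cc(O[Si](C(C)C)(C(C)C)C(C)C)ccc1Br | intermediate
14 | [2-methoxy-4-(triisopropylsilyloxy)phenyl]magnesium bromide | COc1cc(O[Si](C(C)C)(C(C)C)C(C)C)ccc1[Mg]Br | intermediate (not isolated)
15 | rac-1-[2-methoxy-4-(triisopropylsilyloxy)phenyl]-2-[3,4-dimethoxy-5-(2-methylbut-3-en-2-yl)-2-(triisopropylsilyloxy)phenyl]ethanol | COc1cc(O[Si](C(C)C)(C(C)C)C(C)C)ccc1C(O)Cc1cc(C(C)(C)C=C)c(OC)c(OC)c1O[Si](C(C)C)(C(C)C)C(C)C | intermediate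
16 | 1-[2-methoxy-4-(triisopropylsilyloxy)phenyl]-2-[3,4-dimethoxy-5-(2-methylbut-3-en-2-yl)-2-(triisopropylsilyloxy)phenyl]ethanone | COc1cc(O[Si](C(C)C)(C(C)C)C(C)C)ccc1C(=O)Cc1cc(C(C)(C)C=C)c(OC)c(OC)c1O[Si](C(C)C)(C(C)C)C(C)C | intermediate
17 | 2-diazo-1-[2-methoxy-4-(triisopropylsilyloxy)phenyl]-2-[3,4-dimethoxy-5-(2-methylbut-3-en-2-yl)-2-(triisopropylsilyloxy)phenyl]ethanone | COc1cc(O[Si](C(C)C)(C(C)C)C(C)C)ccc1C(=O)C(=[N+]=[N-])c1cc(C(C)(C)C=C)c(OC)c(OC)c1O[Si](C(C)C)(C(C)C)C(C)C | intermediate
18 | rhodium carbene formed from 17 on Rh2(S-PTTL)4 ([Rh] in the SMILES stands for the Rh2(S-PTTL)4 unit) | COc1cc(O[Si](C(C)C)(C(C)C)C(C)C)ccc1C(=O)C(=[Rh])c1cc(C(C)(C)C=C)c(OC)c(OC)c1O[Si](C(C)C)(C(C)C)C(C)C | intermediate (not isolated)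
19 | (R)-7,2'-bis-O-(triisopropylsilyl)pervilleanone, (3R)-3-[3,4-dimethoxy-5-(2-methylbut-3-en-2-yl)-2-(triisopropylsilyloxy)phenyl]-7-(triisopropylsilyloxy)chroman-4-one | C=CC(C)(C)c1cc([C@@H]2COc3cc(O[Si](C(C)C)(C(C)C)C(C)C)ccc3C2=O)c(O[Si](C(C)C)(C(C)C)C(C)C)c(OC)c1OC | intermediate
20 | pervilleanone, (3R)-7-hydroxy-3-[2-hydroxy-3,4-dimethoxy-5-(2-methylbut-3-en-2-yl)phenyl]chroman-4-one | C=CC(C)(C)c1cc([C@@H]2COc3cc(O)ccc3C2=O)c(O)c(OC)c1OC | target

**Step count**

Total: 13 steps. Longest linear sequence: 12 steps (steps 1–7 and 9–13, from 2-methoxyresorcinol); step 8 is a one-step side branch.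

**Steps most likely to fail**

1. Step 12. The carbene may be used up by ylide formation at the methoxy oxygen followed by methyl shift, by dimerisation, or by reaction with the vinyl group of a second molecule before the slow insertion into a primary C–H bond occurs; the ligands may also discriminate the two carbene faces poorly. The fallback sets out from 16 and returns at 19. MgI2 etherate (toluene–Et2O, 60 °C) should cleave only the ring A methyl ether that is chelated to the ketone and give the ortho-hydroxy deoxybenzoin F1. N,N-Dimethylformamide dimethyl acetal (toluene, 100 °C) then supplies C2 and closes ring C to the isoflavone F2. Transfer hydrogenation with RuCl(p-cymene)[(R,R)-TsDPEN] and HCO2H/Et3N (the catalyst enantiomer chosen to give the 3R series) reduces C2=C3 and then the ketone, with dynamic kinetic resolution through the rapidly enolising isoflavanone, to give the cis-(3R,4R)-isoflavan-4-ol F3. DMP with pyridine oxidises C4 without touching C3 and gives 19.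

2. Step 3. The allyl group may migrate to the methoxy-bearing ortho carbon and on to C1 with loss of the formyl group, or the first-formed ortho-(2-methylbut-3-en-2-yl)phenol may rearrange further or cyclise onto its alkene. The fallback sets out from 3 and returns at 10. NBS (MeCN, 0 °C) brominates C5, the position ortho to the 4-hydroxyl and para to the 2-hydroxyl, to give the bromo aldehyde F4. MeI/K2CO3 methylates O-4 as in step 4 to give the dimethoxy bromophenol F5, and TIPSOTf/2,6-lutidine gives the silyl ether F6. Methoxymethylenation as in step 6 gives the bromo enol ether F7, which no longer carries an aldehyde that could react with an allylboron reagent. A palladium-catalysed γ-selective Suzuki–Miyaura coupling of F7 with prenylboronic acid pinacol ester (Pd(OAc)2, a bulky biarylphosphine chosen for branched selectivity, K3PO4, aqueous THF, 40–70 °C) attaches the 2-methylbut-3-en-2-yl group at C5' and gives 10.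

3. Step 9. The Grignard reagent may deprotonate the enolisable arylacetaldehyde, which then condenses with itself instead of undergoing 1,2-addition. The fallback sets out from 13 (through 14) and from 9, returns at 16, and bypasses steps 6, 7, 9 and 10. Grignard reagent 14 is quenched with DMF to give 2-methoxy-4-(triisopropylsilyloxy)benzaldehyde F8. Kabachnik–Fields condensation with aniline and diphenyl phosphite gives the α-anilino phosphonate F9. Its anion (Cs2CO3, THF–iPrOH, rt) condenses with aldehyde 9 in a Horner–Wadsworth–Emmons-type olefination to the N-phenyl enamine F10, and dilute aqueous HCl in THF hydrolyses it to ketone 16.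

**Further compounds**

F1 | step 12 | 1-[2-hydroxy-4-(triisopropylsilyloxy)phenyl]-2-[3,4-dimethoxy-5-(2-methylbut-3-en-2-yl)-2-(triisopropylsilyloxy)phenyl]ethanone | Oc1cc(O[Si](C(C)C)(C(C)C)C(C)C)ccc1C(=O)Cc1cc(C(C)(C)C=C)c(OC)c(OC)c1O[Si](C(C)C)(C(C)C)C(C)C
F2 | step 12 | 3-[3,4-dimethoxy-5-(2-methylbut-3-en-2-yl)-2-(triisopropylsilyloxy)phenyl]-7-(triisopropylsilyloxy)-4H-chromen-4-one | C=CC(C)(C)c1cc(C2=COc3cc(O[Si](C(C)C)(C(C)C)C(C)C)ccc3C2=O)c(O[Si](C(C)C)(C(C)C)C(C)C)c(OC)c1OC
F3 | step 12 | (3R,4R)-3-[3,4-dimethoxy-5-(2-methylbut-3-en-2-yl)-2-(triisopropylsilyloxy)phenyl]-7-(triisopropylsilyloxy)chroman-4-ol (cis) | C=CC(C)(C)c1cc([C@@H]2COc3cc(O[Si](C(C)C)(C(C)C)C(C)C)ccc3[C@@H]2O)c(O[Si](C(C)C)(C(C)C)C(C)C)c(OC)c1OC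
F4 | step 3 | 5-bromo-2,4-dihydroxy-3-methoxybenzaldehyde | O=Cc1cc(Br)c(O)c(OC)c1O
F5 | step 3 | 5-bromo-2-hydroxy-3,4-dimethoxybenzaldehyde | O=Cc1cc(Br)c(OC)c(OC)c1O
F6 | step 3 | 5-bromo-3,4-dimethoxy-2-(triisopropylsilyloxy)benzaldehyde | O=Cc1cc(Br)c(OC)c(OC)c1O[Si](C(C)C)(C(C)C)C(C)C
F7 | step 3 | [4-bromo-2,3-dimethoxy-6-(2-methoxyethenyl)phenoxy]triisopropylsilane (E/Z mixture) | COC=Cc1cc(Br)c(OC)c(OC)c1O[Si](C(C)C)(C(C)C)C(C)C
F8 | step 9 | 2-methoxy-4-(triisopropylsilyloxy)benzaldehyde | COc1cc(O[Si](C(C)C)(C(C)C)C(C)C)ccc1C=O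
F9 | step 9 | diphenyl {anilino[2-methoxy-4-(triisopropylsilyloxy)phenyl]methyl}phosphonate (racemic) | COc1cc(O[Si](C(C)C)(C(C)C)C(C)C)ccc1C(Nc1ccccc1)P(=O)(Oc1ccccc1)Oc1ccccc1
F10 | step 9 | N-{2-[3,4-dimethoxy-5-(2-methylbut-3-en-2-yl)-2-(triisopropylsilyloxy)phenyl]-1-[2-methoxy-4-(triisopropylsilyloxy)phenyl]ethenyl}aniline | COc1cc(O[Si](C(C)C)(C(C)C)C(C)C)ccc1C(Nc1ccccc1)=Cc1cc(C(C)(C)C=C)c(OC)c(OC)c1O[Si](C(C)C)(C(C)C)C(C)C
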